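The easy entry in our ledger is the trapped intermediate, which rises at each reading of the south-west run. Every mole of starting complex charged stands either there or in the pool of exchanging complexes, so we book that entry first and divide the rest.

| flask | starting complex | incoming ligand | capture agent | remark | time |
|---|---|---|---|---|---|
| north-west | 0.20 M | 1.8 equiv | 0.077 M | run made earlier |  |
| north | 0.20 M | 1.8 equiv | 0.19 M | run made earlier |  |
| south-west | 0.20 M | 1.8 equiv | 0.56 M | run made earlier |  |
| amber | 0.20 M | 1.80 equiv | 0.0600 M |  | 3.0 h |
| blue | 0.20 M | 1.80 equiv | 0.540 M |  | 3.0 h |
| violet | 0.20 M | 1.80 equiv | 0.180 M |  | 3.0 h |

| run | time / min | complex with one exchanged / % | complex with two exchanged / % | complex with three exchanged / % | starting complex / % | trapped intermediate / % |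
|---|---|---|---|---|---|---|
| north-west | 8.00 | 21 | 2 | 1 | 80 | 2 |
| north-west | 15.0 | 30 | 3 | 0 | 65 | 2 |
| north-west | 40.0 | 33 | 6 | 0 | 54 | 3 |
| north-west | 90.0 | 27 | 9 | 4 | 53 | 3 |
| north | 12.0 | 26 | 1 | 1 | 68 | 0 |
| north | 30.0 | 34 | 7 | 0 | 54 | 3 |
| north | 60.0 | 30 | 11 | 3 | 52 | 7 |
| north | 90.0 | 27 | 9 | 4 | 50 | 12 |
| south-west | 8.00 | 18 | 1 | 1 | 75 | 2 |
| south-west | 15.0 | 29 | 2 | 1 | 65 | 5 |
| south-west | 40.0 | 28 | 4 | 4 | 50 | 12 |
| south-west | 90.0 | 18 | 5 | 3 | 43 | 27 |

(standard deviation of a reading: 1.5 percentage points)

- the analysis behind the earlier runs scatters by 1.5 percentage points, standard deviation

- which of these there is most of at the end, counted by the starting complex in it, amber (starting complex / trapped intermediate / complex with one exchanged / complex with three exchanged / complex with two exchanged)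
- which of these there is most of at the end, counted by the starting complex in it, blue (starting complex / trapped intermediate / complex with one exchanged / complex with three exchanged / complex with two exchanged)
- which of these there is most of at the end, counted by the starting complex in it, violet (starting complex / trapped intermediate / complex with one exchanged / complex with three exchanged / complex with two exchanged)
- how much there is at the end of the one of these that leads, in percent of the starting complex charged: amber
- how much there is at the end of the one of these that leads, in percent of the starting complex charged: blue
- how much there is at the end of the one of these that leads, in percent of the starting complex charged: violet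

Between 40.0 min and 90.0 min of the south-west run the trapped share gains 15 percentage points, while the complex with one exchanged averages 23.0%. With capture agent charged at 0.56 M, this reads as a trapping constant of 0.0233 /M/min. At the last reading of the south-west run that complex is 24.7% of the pool. So we carry the drain constant, the fraction of the pool trapped per minute and per unit molarity of capture agent, 0.00574 /M/min. Multiplied by the capture agent, it is a pseudo-first-order constant. We assume that each trapped intermediate spends one capture agent.

For blue we borrow the trapped share of the south-west run at 90.0 min, since that run's capture agent, 0.56 M, stands near blue's 0.540 M and the other charges are the same. Holding pool and agent fixed gives 45.3% trapped. Putting that answer back, with pool and agent at their means, gives 42.4%. The starting complex, at its south-west share of the pool, books 33.9%, the complex with one exchanged 14.2%, and the remaining 9.50% closes the books on the two higher complexes. Trapped leads blue in our reckoning, with more than the starting complex. The same two rounds from an empty ledger, counting no lag and borrowing the south-west shares of the pool, give amber 6.20%, then 5.39% trapped, with starting complex at 55.7%. For violet they give 18.6%, then 15.1% trapped, with starting complex at 50.0%. In our reckoning, starting complex leads amber with more than the trapped intermediate and the complex with one exchanged, and it leads violet in the same way.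

The forecast, which calls trapping “an irreversible drain on the exchange pool”, names starting complex for amber at 50% (46% to 54%), trapped intermediate for blue at 44% (37% to 52%), and starting complex for violet at 46% (41% to 50%). Our figures stand higher for amber and violet, and lower for blue.

The flasks give starting complex at 52.5% in amber, trapped intermediate at 41.6% in blue, and starting complex at 47.5% in violet.

    starting complex + incoming ligand ⇌ leaving ligand + complex with one exchanged (K = 0.390, k = 0.0970 /M/min)
    complex with one exchanged + incoming ligand ⇌ leaving ligand + complex with two exchanged (K = 0.300, k = 0.0450 /M/min)
    complex with two exchanged + incoming ligand ⇌ leaving ligand + complex with three exchanged (K = 0.910, k = 0.0470 /M/min)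
    complex with one exchanged + capture agent → trapped intermediate (k = 0.0240 /M/min)
    incoming ligand → decomposed reagent (k = 0.00120 /min)

Blue has not come to rest: with the capture agent left at the end, the drain constant gives the pool a half-life of 4.40 h, longer than the run. At 30.0 h blue holds 88.1% trapped and 11.5% starting complex, while amber's starting complex stands at 60.3% with 12.8% of its incoming ligand left. The neighbour of amber charged with 1.10 equiv of incoming ligand has the same capture agent, so the drain constant, with the same borrowed shares, again gives 5.39% trapped; that flask holds 5.79% at 3.00 h.

Readings and results are calculated with made-up constants; scatter was added.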